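**Strategy.** In daucane numbering, everything rests on disconnecting the C5–C6 bond of the seven-membered ring. C6, the ester-bearing carbon, is bonded to ring-fusion C5, and C5 with the isopropyl-bearing C4 can be carried as the alkene of the five-membered ring. An acylium ion at C6 therefore adds to C5, the charge settles on tertiary C4, and proton loss returns a C4=C5 enone. One operation closes the seven-membered ring (C1, C5–C10), installs the C6 oxygen and leaves the enone through which the C4 hydroxyl and C5 hydrogen are later set. The precursor is an (R)-3-isopropyl-1-methylcyclopentene whose quaternary C1 carries a (Z)-3-methylpent-3-enoyl chloride chain.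

Key step: step 8

Remark 1: numbering follows the daucane skeleton: C1 is the quaternary ring-fusion carbon with the methyl group, C4 the tertiary carbinol with the isopropyl group, C5 the ring-fusion methine, C6 the acyloxy carbon, C8 and C9 the oxirane carbons; C2, C3, C7 and C10 are methylenes. β is the face of the C1 methyl. The target is read as (1R,4R,5S,6R,8R,9S): 4β-OH, 5α-H (trans ring fusion), 6β-aroyloxy, 8α,9α-epoxide.

Remark 2: dauca-4,8-dien-6-one is a conjugated enone with an isolated β′,γ′-alkene (C8=C9 is not in conjugation). While the C6 ketone is present, base and protic acid are kept away so that this alkene does not migrate.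

Remark 3: 2 and 10 are taken as purchased solutions, 8 and 22 as purchased solids.

**Step 1**
Reactants: 1 3-methylcyclopent-2-en-1-one; 2 (1,3-dioxolan-2-ylmethyl)magnesium bromide
Product: 4 (R)-3-(1,3-dioxolan-2-ylmethyl)-3-methylcyclopent-1-en-1-yl trifluoromethanesulfonate, via magnesium enolate 3 (not isolated)
Conditions: Cu(OTf)2 (3 mol%), chiral hydroxyalkyl imidazolinium salt (NHC ligand precursor, 4 mol%), Et2O, −30 °C, slow addition of 2; then PhNTf2, DMPU, −30 → 20 °C
Reagents that add atoms: (1,3-dioxolan-2-ylmethyl)magnesium bromide (2), Br[Mg]CC1OCCO1; N-phenylbis(trifluoromethanesulfonimide), FC(F)(F)S(=O)(=O)N(c1ccccc1)S(=O)(=O)C(F)(F)F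
Why: Copper-catalysed asymmetric conjugate addition of a Grignard reagent to a β-substituted cyclic enone creates the quaternary C1 centre, the chiral NHC–copper complex (ligand enantiomer chosen for the R product) selecting the enone face, and O-sulfonylation of the regiodefined magnesium enolate fixes the alkene between C4 and C5.

**Step 2**
Reactants: 4; 5 isopropylmagnesium chloride
Product: 6 2-{[(R)-3-isopropyl-1-methylcyclopent-2-en-1-yl]methyl}-1,3-dioxolane
Conditions: Fe(acac)3 (5 mol%), THF/NMP, −30 °C
Reagents that add atoms: isopropylmagnesium chloride (5), CC(C)[Mg]Cl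
Why: Iron-catalysed Kumada-type cross-coupling of an alkenyl triflate with a secondary alkyl Grignard reagent replaces the triflate by isopropyl without moving the alkene, and the acetal and the quaternary stereocentre are not touched.

**Step 3**
Reactants: 6
Product: 7 [(R)-3-isopropyl-1-methylcyclopent-2-en-1-yl]acetaldehyde
Conditions: 1 M HCl, THF, 20 °C
Reagents that add atoms: water, O
Why: Acid-catalysed acetal hydrolysis frees the aldehyde under dilute aqueous conditions that should not protonate the trisubstituted ring alkene.

**Step 4**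
Reactants: 7; 8 ethyltriphenylphosphonium iodide
Product: 9 (R)-1-[(Z)-3-iodobut-2-en-1-yl]-3-isopropyl-1-methylcyclopent-2-ene
Conditions: 8, n-BuLi, THF, 20 °C; I2, −78 °C; NaN(SiMe3)2, −20 °C; then 7, −78 → −20 °C
Reagents that add atoms: ethyltriphenylphosphonium iodide (8), CC[P+](c1ccccc1)(c1ccccc1)c1ccccc1.[I-]; iodine, II
Why: Stork–Zhao-type Wittig olefination with the α-iodo ylide behaves like a non-stabilised ylide reaction and should place iodine cis to the C10 chain through the kinetically favoured cis-oxaphosphetane, which fixes the (Z)-trisubstituted alkene geometry needed for ring closure.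

**Step 5**
Reactants: 9; 10 (2-tert-butoxy-2-oxoethyl)zinc chloride
Product: 11 tert-butyl (Z)-5-[(R)-3-isopropyl-1-methylcyclopent-2-en-1-yl]-3-methylpent-3-enoate
Conditions: Pd(PPh3)4 (5 mol%), THF, 50 °C
Reagents that add atoms: (2-tert-butoxy-2-oxoethyl)zinc chloride (10), CC(C)(C)OC(=O)C[Zn]Cl
Why: Negishi cross-coupling of a Reformatsky reagent with an alkenyl iodide proceeds with retention of alkene geometry and should give the β,γ-unsaturated ester directly, with no step that could draw the alkene into conjugation.

**Step 6**
Reactants: 11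
Product: 13 (Z)-5-[(R)-3-isopropyl-1-methylcyclopent-2-en-1-yl]-3-methylpent-3-enoic acid, via trimethylsilyl ester 12 (not isolated)
Conditions: Me3SiOTf, 2,6-lutidine, CH2Cl2, 0 °C; then H2O
Reagents that add atoms: none
Why: Silyl triflate-mediated cleavage of the tert-butyl ester (loss of isobutene, buffered by 2,6-lutidine) and hydrolysis of the silyl ester liberate the acid without aqueous base or protic acid, so the β,γ-alkene should neither migrate nor lose its geometry.

**Step 7**
Reactants: 13
Product: 14 (Z)-5-[(R)-3-isopropyl-1-methylcyclopent-2-en-1-yl]-3-methylpent-3-enoyl chloride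
Conditions: (COCl)2, DMF (cat.), CH2Cl2, 0 → 20 °C; volatiles removed, used crude
Reagents that add atoms: oxalyl chloride, O=C(Cl)C(Cl)=O
Why: Acid chloride formation through the chloroiminium (Vilsmeier-type) catalyst needs no added base, which avoids vinylketene formation from the β,γ-unsaturated acyl chloride.

**Step 8**
Reactants: 14
Product: 16 (R)-dauca-4,8-dien-6-one [(8aR)-3-isopropyl-6,8a-dimethyl-1,2,8,8a-tetrahydroazulen-4(5H)-one], via tertiary chloride 15 (not isolated)
Conditions: SnCl4 (1.2 equiv), CH2Cl2 (0.01 M), −78 → −20 °C; then cold aq. NaHCO3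
Reagents that add atoms: none
Why: SnCl4 abstracts chloride from 14 to give the C6 acylium ion, which adds to C5 of the trisubstituted cyclopentene so that the charge develops on tertiary, isopropyl-bearing C4; the ion pair collapses to tertiary chloride 15, which re-ionises on warming and loses the now α-carbonyl C5 proton to give the conjugated C4=C5 enone. The closest known reaction type is the Lewis-acid-mediated intramolecular acylation of an alkene by an acid chloride (aliphatic Friedel–Crafts or Darzens–Nenitzescu acylation), which is established for cycloheptenone and hydroazulenone formation. The seven-membered ring (C1, C5, C6, C7, C8, C9, C10) closes in the 7-exo-trig mode with respect to the cyclopentene π-bond, C5 becoming a ring atom while C4 stays outside the new ring. No stereocentre is created, because C5 returns to sp2 and C1, the only stereocentre, is not involved. The step needs regioselectivity (C5, not C4) and chemoselectivity (ring alkene, not chain alkene); these are secured by placement of the charge on tertiary C4, by the (Z)-alkene that holds C6 within reach of C5, and by the fact that attack on C8 or C9 would give a three- or four-membered ring. Low temperature, high dilution and the absence of base are meant to suppress vinylketene formation and to keep the C8=C9 alkene out of conjugation.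

**Step 9**
Reactants: 16
Product: 17 (1R,6R)-dauca-4,8-dien-6-ol (6β-OH)
Conditions: (S)-1-methyl-3,3-diphenyl-tetrahydro-1H,3H-pyrrolo[1,2-c][1,3,2]oxazaborole ((S)-Me-CBS, 0.5 equiv), catecholborane, toluene, −78 °C; MeOH, then aq. NaOH wash
Reagents that add atoms: none
Why: Corey–Bakshi–Shibata reduction, in which the oxazaborolidine binds the ketone on the lone pair remote from the bulky, fully substituted C5 side and delivers hydride from catecholborane to the Si face of C6, should give the 6R (6β) allylic alcohol under catalyst control, while catecholborane at −78 °C leaves the C8=C9 alkene alone.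

**Step 10**
Reactants: 17
Product: 18 (1R)-4β,5β-epoxydauc-8-en-6β-ol
Conditions: VO(acac)2 (5 mol%), t-BuOOH (1.1 equiv), CH2Cl2, 0 °C
Reagents that add atoms: tert-butyl hydroperoxide, CC(C)(C)OO
Why: Vanadium-catalysed hydroxyl-directed epoxidation delivers oxygen to the face of C4=C5 on which the 6β-hydroxyl lies (C6–H eclipsing the alkene to avoid allylic strain with the isopropyl group), which sets the C4–O bond β, and the allylic alkene should react much faster than the homoallylic C8=C9 alkene.

**Step 11**
Reactants: 18
Product: 19 (1R)-4β,5β-epoxydauc-8-en-6-one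
Conditions: Dess–Martin periodinane, NaHCO3, CH2Cl2, 0 → 20 °C
Reagents that add atoms: none
Why: Dess–Martin oxidation of the secondary alcohol under bicarbonate buffer should give the α,β-epoxy ketone without opening the tetrasubstituted epoxide or enolising C7.

**Step 12**
Reactants: 19
Product: 20 (1R)-4β-hydroxy-5α-dauc-8-en-6-one (trans-fused)
Conditions: SmI2 (2.2 equiv), THF/MeOH, −78 °C; pH 7 buffer
Reagents that add atoms: none
Why: Single-electron reduction of the α,β-epoxy ketone cleaves the C5–O bond regiospecifically to a trivalent samarium enolate while the C4–O stereocentre is retained, and protonation of C5 by methanol on the α-face, away from the solvated samarium alkoxide on C4 and the C1 methyl, is expected to give the trans-fused aldol, the epimer that can also hold an O4–H···O6 hydrogen bond.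

**Step 13**
Reactants: 20
Product: 21 (1R)-5α-dauc-8-ene-4β,6β-diol
Conditions: Zn(BH4)2, Et2O, −20 °C; then H2O
Reagents that add atoms: none
Why: Chelation-controlled hydride reduction of a β-hydroxy ketone, with zinc bridging O4 and the C6 carbonyl and hydride adding to the α-face opposite the pseudo-axial C1 methyl, should give the syn-1,3-diol with the 6β-hydroxyl under non-basic conditions.

**Step 14**
Reactants: 21; 22 4-acetoxybenzoyl chloride
Product: 23 (1R)-4β-hydroxy-5α-dauc-8-en-6β-yl 4-acetoxybenzoate
Conditions: 4-(dimethylamino)pyridine (0.3 equiv), Et3N, CH2Cl2, 20 → 40 °C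
Reagents that add atoms: 4-acetoxybenzoyl chloride (22), CC(=O)Oc1ccc(cc1)C(Cl)=O
Why: Nucleophile-catalysed acylation by the acid chloride should take place at the secondary C6 hydroxyl only, the tertiary C4 hydroxyl being too hindered to react.

**Step 15**
Reactants: 23
Product: 24 (1R)-8α,9α-epoxy-4β-hydroxy-5α-daucan-6β-yl 4-acetoxybenzoate
Conditions: mCPBA (1.2 equiv), CH2Cl2, 0 °C; aq. NaHCO3 wash
Reagents that add atoms: 3-chloroperoxybenzoic acid (mCPBA), OOC(=O)c1cccc(Cl)c1
Why: Prilezhaev epoxidation of the only remaining alkene should occur on the α-face, because the β-face is screened by the pseudo-axial C1 methyl and the C6 aroyloxy group, which sets C8 and C9.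

**Step 16**
Reactants: 24
Product: 25 (1R,4R,5S,6R,8R,9S)-8,9-epoxy-4-hydroxydaucan-6-yl 4-hydroxybenzoate (target)
Conditions: NH4OAc, MeOH/H2O (4:1), 20 °C
Reagents that add atoms: none
Why: Ammonium acetate-mediated methanolysis removes the phenolic acetate, which is far more electrophilic than the hindered alkyl aroate, under near-neutral conditions that should spare the epoxide and the C6 ester.

**Compound list**

1 | 3-methylcyclopent-2-en-1-one | CC1=CC(=O)CC1 | starting material
2 | (1,3-dioxolan-2-ylmethyl)magnesium bromide | Br[Mg]CC1OCCO1 | starting material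
3 | bromomagnesium (R)-3-(1,3-dioxolan-2-ylmethyl)-3-methylcyclopent-1-en-1-olate | Br[Mg]OC1=C[C@@](C)(CC2OCCO2)CC1 | intermediate
4 | (R)-3-(1,3-dioxolan-2-ylmethyl)-3-methylcyclopent-1-en-1-yl trifluoromethanesulfonate | O=S(=O)(OC1=C[C@@](C)(CC2OCCO2)CC1)C(F)(F)F | intermediate
5 | isopropylmagnesium chloride | CC(C)[Mg]Cl | starting material
6 | 2-{[(R)-3-isopropyl-1-methylcyclopent-2-en-1-yl]methyl}-1,3-dioxolane | CC(C)C1=C[C@@](C)(CC2OCCO2)CC1 | intermediate
7 | [(R)-3-isopropyl-1-methylcyclopent-2-en-1-yl]acetaldehyde | CC(C)C1=C[C@@](C)(CC=O)CC1 | intermediate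
8 | ethyltriphenylphosphonium iodide | CC[P+](c1ccccc1)(c1ccccc1)c1ccccc1.[I-] | starting material
9 | (R)-1-[(Z)-3-iodobut-2-en-1-yl]-3-isopropyl-1-methylcyclopent-2-ene | CC(C)C1=C[C@@](C)(C/C=C(C)\I)CC1 | intermediate
10 | (2-tert-butoxy-2-oxoethyl)zinc chloride | CC(C)(C)OC(=O)C[Zn]Cl | starting material
11 | tert-butyl (Z)-5-[(R)-3-isopropyl-1-methylcyclopent-2-en-1-yl]-3-methylpent-3-enoate | CC(C)C1=C[C@@](C)(C/C=C(C)\CC(=O)OC(C)(C)C)CC1 | intermediate
12 | trimethylsilyl (Z)-5-[(R)-3-isopropyl-1-methylcyclopent-2-en-1-yl]-3-methylpent-3-enoate | CC(C)C1=C[C@@](C)(C/C=C(C)\CC(=O)O[Si](C)(C)C)CC1 | intermediate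
13 | (Z)-5-[(R)-3-isopropyl-1-methylcyclopent-2-en-1-yl]-3-methylpent-3-enoic acid | CC(C)C1=C[C@@](C)(C/C=C(C)\CC(O)=O)CC1 | intermediate
14 | (Z)-5-[(R)-3-isopropyl-1-methylcyclopent-2-en-1-yl]-3-methylpent-3-enoyl chloride | CC(C)C1=C[C@@](C)(C/C=C(C)\CC(Cl)=O)CC1 | intermediate
15 | (1R)-4-chlorodauc-8-en-6-one, cis ring fusion (5β-H), configuration at C4 not defined | CC(C)C1(Cl)CC[C@]2(C)CC=C(C)CC(=O)[C@H]12 | intermediate
16 | (R)-dauca-4,8-dien-6-one | CC(C)C1=C2C(=O)CC(C)=CC[C@@]2(C)CC1 | intermediate
17 | (1R,6R)-dauca-4,8-dien-6-ol (6β-OH) | CC(C)C1=C2[C@H](O)CC(C)=CC[C@@]2(C)CC1 | intermediate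
18 | (1R)-4β,5β-epoxydauc-8-en-6β-ol | CC(C)[C@]13CC[C@]2(C)CC=C(C)C[C@@H](O)[C@@]21O3 | intermediate
19 | (1R)-4β,5β-epoxydauc-8-en-6-one | CC(C)[C@]13CC[C@]2(C)CC=C(C)CC(=O)[C@@]21O3 | intermediate
20 | (1R)-4β-hydroxy-5α-dauc-8-en-6-one | CC(C)[C@]1(O)CC[C@]2(C)CC=C(C)CC(=O)[C@H]21 | intermediate
21 | (1R)-5α-dauc-8-ene-4β,6β-diol | CC(C)[C@]1(O)CC[C@]2(C)CC=C(C)C[C@@H](O)[C@H]21 | intermediate
22 | 4-acetoxybenzoyl chloride | CC(=O)Oc1ccc(cc1)C(Cl)=O | starting material
23 | (1R)-4β-hydroxy-5α-dauc-8-en-6β-yl 4-acetoxybenzoate | CC(C)[C@]1(O)CC[C@]2(C)CC=C(C)C[C@@H](OC(=O)c3ccc(OC(C)=O)cc3)[C@H]21 | intermediate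
24 | (1R)-8α,9α-epoxy-4β-hydroxy-5α-daucan-6β-yl 4-acetoxybenzoate | CC(C)[C@]1(O)CC[C@]2(C)C[C@@H]3O[C@]3(C)C[C@@H](OC(=O)c3ccc(OC(C)=O)cc3)[C@H]21 | intermediate
25 | (1R,4R,5S,6R,8R,9S)-8,9-epoxy-4-hydroxydaucan-6-yl 4-hydroxybenzoate (CNP0163817.3) | CC(C)[C@]1(O)CC[C@]2(C)C[C@@H]3O[C@]3(C)C[C@@H](OC(=O)c3ccc(O)cc3)[C@H]21 | target

**Totals.** Total step count: 16. Longest linear sequence: 16 steps (from 1).

**Steps most likely to fail**

Step 8. What may go wrong: loss of the doubly activated C7 proton from the acylium ion (vinylketene formation), acid-induced migration of the C8=C9 alkene into conjugation, or protonation of that alkene followed by cation–alkene cyclisation onto the cyclopentene; each can outrun closure of the seven-membered ring. Fallback (sets out from 9, returns at 16): the ring is closed at C7–C8 by organopalladium chemistry instead. Aliphatic Friedel–Crafts acetylation of 9 at C5 (acetyl chloride, SnCl4, CH2Cl2, −78 °C), which involves no β,γ-unsaturated acyl chloride, should give 1-{(5R)-5-[(Z)-3-iodobut-2-en-1-yl]-2-isopropyl-5-methylcyclopent-1-en-1-yl}ethan-1-one F1. Kinetic enolisation of the acetyl group (LiN(SiMe3)2, THF, −78 °C) and intramolecular α-alkenylation of the ketone by the (Z)-alkenyl iodide under zerovalent palladium catalysis (Pd(PPh3)4) should then give 16 with the C8=C9 alkene already in place.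

Step 12. What may go wrong: poor facial selectivity in the protonation of the samarium enolate at C5 (protonation on the β-face gives the cis-fused epimer), together with retro-aldol cleavage or dehydration of the tertiary aldol. Fallback (sets out from 18, returns at 20; no new compound, F0): semipinacol rearrangement of the 2,3-epoxy alcohol. A chelating Lewis acid (ZnBr2, CH2Cl2, 0 °C) bridges the C6 hydroxyl and the epoxide oxygen, and H-6, which lies antiperiplanar to the C5–O bond on the α-face, migrates to C5 as that bond breaks. The C6 ketone, the C4 hydroxyl and the 5α-hydrogen would then arise in one stereospecific step without an enolate, and step 11 is bypassed.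

Step 9. What may go wrong: poor facial selectivity at C6 if catalyst-controlled hydride delivery is mismatched with the intrinsic bias of the twisted, hindered enone (the C8–C10 segment of the seven-membered ring lies on the α-face). This would give the 6α-alcohol, which would direct the epoxidation to the wrong face. Fallback (sets out from 16, returns at 17): substrate-controlled 1,2-reduction under Luche conditions (NaBH4, CeCl3·7H2O, MeOH, −78 °C) to (1R,6S)-dauca-4,8-dien-6-ol F2. Mitsunobu inversion with 4-nitrobenzoic acid (PPh3, diisopropyl azodicarboxylate, THF, 0 °C) then gives (1R,6R)-dauca-4,8-dien-6-yl 4-nitrobenzoate F3, and methanolysis (K2CO3, MeOH, 0 °C) gives 17.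

**Further compounds**

F1 | step 8 | 1-{(5R)-5-[(Z)-3-iodobut-2-en-1-yl]-2-isopropyl-5-methylcyclopent-1-en-1-yl}ethan-1-one | CC(C)C1=C(C(C)=O)[C@@](C)(C/C=C(C)\I)CC1
F0 | step 12 | none | none
F2 | step 9 | (1R,6S)-dauca-4,8-dien-6-ol (6α-OH) | CC(C)C1=C2[C@@H](O)CC(C)=CC[C@@]2(C)CC1
F3 | step 9 | (1R,6R)-dauca-4,8-dien-6-yl 4-nitrobenzoate | CC(C)C1=C2[C@H](OC(=O)c3ccc(cc3)[N+]([O-])=O)CC(C)=CC[C@@]2(C)CC1
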